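Everything rests on cutting the cyclopentane ring into two pieces. The key step exploits that its carbinol carbon C(OH)Me lies between the ring CH2 and the ring CH that carries the CH2 link to the triketone ring (an acetone 1,3-dianion pattern), while the isopropenyl-bearing CH and its CH2 neighbour are an isoprene unit. In one flask the dianion of an acetonyl phosphonate is alkylated at its terminal carbon by an isoprene-derived allylic chloride, and the enolate then closes the ring by enantioselective palladium-catalysed allylic alkylation: the CH2–CH2 bond and the CH–CH bond form and the π-allyl remainder becomes the isopropenyl group. The precursors are a C5 chloro carbonate and dimethyl (2-oxopropyl)phosphonate.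

Key step: step 3

Remark: 10, 11 and 12 are mixtures of enol tautomers and are drawn in the tautomer of the target; in step 3 the (R,R)-ligand is assumed to give the required sense of induction, and its mirror image is used if the sense proves opposite.

Step 1
Reactants: 1 2-methyl-2-vinyloxirane (isoprene monoxide, racemic)
Product: 2 (E)-4-chloro-2-methylbut-2-en-1-ol
Conditions: TiCl4, CH2Cl2, −85 °C; 1 M aq. HCl
Reagents that add atoms: titanium tetrachloride, Cl[Ti](Cl)(Cl)Cl
Why: The Lewis acid activates the vinyl epoxide and chloride is delivered to the vinyl terminus with allylic transposition (SN2′ opening of a vinyl oxirane), which should give the primary allylic chloride and the trisubstituted (E)-alkene.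

Step 2
Reactants: 2 (E)-4-chloro-2-methylbut-2-en-1-ol
Product: 3 tert-butyl (E)-4-chloro-2-methylbut-2-en-1-yl carbonate
Conditions: Boc2O, DMAP (cat.), CH2Cl2, 0 °C to rt
Reagents that add atoms: di-tert-butyl dicarbonate, CC(C)(C)OC(=O)OC(=O)OC(C)(C)C
Why: DMAP-catalysed O-acylation of the primary allylic alcohol gives a tert-butyl carbonate, a leaving group that zerovalent palladium ionises readily but that is too hindered to be attacked by the carbanion of step 3.

Step 3
Reactants: 3 tert-butyl (E)-4-chloro-2-methylbut-2-en-1-yl carbonate; 4 dimethyl (2-oxopropyl)phosphonate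
Product: 7 dimethyl [(1R,5R)-2-oxo-5-(prop-1-en-2-yl)cyclopentyl]phosphonate, via phosphonate dianion 5 (not isolated), via acyclic enolate 6 (not isolated)
Conditions: 4, NaH, THF, 0 °C; n-BuLi, 0 °C; 3, −78 to 0 °C; then Pd2(dba)3·CHCl3 (2.5 mol%), N,N'-[(1R,2R)-cyclohexane-1,2-diyl]bis[2-(diphenylphosphanyl)benzamide] ((R,R)-DACH-phenyl ligand, 7.5 mol%), 0 °C to rt; aq. NH4Cl
Reagents that add atoms: none
Why: The dianion 5 reacts at its terminal carbon with the allylic chloride of 3 (SN2), which forms the bond between the two ring methylenes and leaves the β-keto phosphonate enolate 6; zerovalent palladium then ionises the allylic carbonate and the enolate carbon attacks the near terminus of the 2-methyl-π-allyl unit, which forms the CH–CH bond, closes the ring and leaves the rest of the allyl unit as the isopropenyl group. The closest known reaction types are the terminal alkylation of β-keto phosphonate dianions and the intramolecular Tsuji–Trost allylic alkylation of 3-oxo-oct-6-enoates with an allylic leaving group to 2-carbalkoxy-3-vinylcyclopentanones. The five-membered ring closes in the 5-exo mode (formally 5-(enolendo)-exo-trig, at a π-allyl palladium cation). The isopropenyl-bearing stereocentre is set by the chiral ligand: the two diastereomeric π-allyl complexes interconvert by η3–η1–η3 isomerisation through the unsubstituted CH2 terminus, so the ligand pocket selects the allyl face in the bond-forming step; the phosphorus-bearing centre is epimerisable, should settle trans, and is erased in step 4. The step needs terminal over internal alkylation of the nucleophile (secured by the dianion, whose terminal carbanion is the more reactive site), attack at chloride rather than at the carbonate (secured by the hindered tert-butyl group), and C- over O-allylation with five- over seven-membered closure (O-allylation is reversible under palladium catalysis and should funnel to the cyclopentanone, and attack at the near terminus is kinetically favoured).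

Step 4
Reactants: 7 dimethyl [(1R,5R)-2-oxo-5-(prop-1-en-2-yl)cyclopentyl]phosphonate
Product: 8 (R)-2-methylidene-3-(prop-1-en-2-yl)cyclopentan-1-one
Conditions: 37% aq. HCHO, K2CO3, THF/H2O, 0 °C, short reaction time; used at once
Reagents that add atoms: formaldehyde, C=O
Why: Horner–Wadsworth–Emmons olefination of the cyclic β-keto phosphonate with formaldehyde places the exocyclic methylene at the former phosphorus-bearing carbon, and the weak base, low temperature and short contact time are chosen to leave the doubly allylic C-3 stereocentre untouched.

Step 5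
Reactants: 9 2,4,6-trihydroxybenzophenone
Product: 10 2-benzoyl-3,5-dihydroxy-6,6-bis(3-methylbut-2-en-1-yl)cyclohexa-2,4-dien-1-one
Conditions: prenyl bromide (2.1 equiv), NaOMe, MeOH, 0 °C to rt
Reagents that add atoms: prenyl bromide (1-bromo-3-methylbut-2-ene), CC(C)=CCBr
Why: C-Alkylation of the phloroglucinol polyanion, in which the second prenyl group enters in part at the already prenylated ring carbon with loss of aromaticity (dearomatising geminal alkylation, as in lupulone-type syntheses), should give 10, to be separated from the aromatic 3,5-diprenyl isomer.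

Step 6
Reactants: 8 (R)-2-methylidene-3-(prop-1-en-2-yl)cyclopentan-1-one; 10 2-benzoyl-3,5-dihydroxy-6,6-bis(3-methylbut-2-en-1-yl)cyclohexa-2,4-dien-1-one
Product: 11 2-benzoyl-3,5-dihydroxy-6,6-bis(3-methylbut-2-en-1-yl)-4-{[(1R,5S)-2-oxo-5-(prop-1-en-2-yl)cyclopentyl]methyl}cyclohexa-2,4-dien-1-one
Conditions: 10 (1.05 equiv), DBU (2 equiv), THF, −20 °C; 8; to rt, then rt for equilibration; aq. citric acid
Reagents that add atoms: none
Why: Michael addition of the only nucleophilic ring carbon of 10 (C-4, the CH between the two enolic carbons) to the exocyclic enone, after which the α-centre of the ketone should equilibrate under the basic conditions to the more stable 2,3-trans arrangement (thermodynamic control), which sets the ring carbon that bears the CH2 link.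

Step 7
Reactants: 11 2-benzoyl-3,5-dihydroxy-6,6-bis(3-methylbut-2-en-1-yl)-4-{[(1R,5S)-2-oxo-5-(prop-1-en-2-yl)cyclopentyl]methyl}cyclohexa-2,4-dien-1-one
Product: 12 hypercalin B, 2-benzoyl-3,5-dihydroxy-4-{[(1R,2S,5S)-2-hydroxy-2-methyl-5-(prop-1-en-2-yl)cyclopentyl]methyl}-6,6-bis(3-methylbut-2-en-1-yl)cyclohexa-2,4-dien-1-one
Conditions: MeMgBr (6 equiv), LaCl3·2LiCl, THF, −78 to 0 °C; aq. NH4Cl
Reagents that add atoms: methylmagnesium bromide, C[Mg]Br
Why: 1,2-Addition of the Grignard reagent to the cyclopentanone (LaCl3·2LiCl favours addition over enolisation, and the acidic triketone is masked in situ as its magnesium bis-enolate) should occur anti to the adjacent CH2-linked side chain (1,2-induction, as in reductions of 2,3-trans-disubstituted cyclopentanones), placing the hydroxyl cis to that chain.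

Compound list
1 | 2-methyl-2-vinyloxirane (racemic) | CC1(C=C)CO1 | starting material
2 | (E)-4-chloro-2-methylbut-2-en-1-ol | ClC/C=C(C)/CO | intermediate
3 | tert-butyl (E)-4-chloro-2-methylbut-2-en-1-yl carbonate | ClC/C=C(C)/COC(=O)OC(C)(C)C | intermediate
4 | dimethyl (2-oxopropyl)phosphonate | COP(=O)(OC)CC(C)=O | starting material
5 | sodium lithium 1,3-dianion of dimethyl (2-oxopropyl)phosphonate | COP(=O)(OC)[CH-]C(=O)[CH2-].[Na+].[Li+] | intermediate
6 | sodium enolate of dimethyl [(E)-7-(tert-butoxycarbonyloxy)-6-methyl-2-oxohept-5-en-1-yl]phosphonate | COP(=O)(OC)[CH-]C(=O)CC/C=C(C)/COC(=O)OC(C)(C)C.[Na+] | intermediate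
7 | dimethyl [(1R,5R)-2-oxo-5-(prop-1-en-2-yl)cyclopentyl]phosphonate | C=C(C)[C@H]1CCC(=O)[C@@H]1P(=O)(OC)OC | intermediate
8 | (R)-2-methylidene-3-(prop-1-en-2-yl)cyclopentan-1-one | C=C(C)[C@H]1CCC(=O)C1=C | intermediate
9 | 2,4,6-trihydroxybenzophenone | O=C(c1ccccc1)c1c(O)cc(O)cc1O | starting material
10 | 2-benzoyl-3,5-dihydroxy-6,6-bis(3-methylbut-2-en-1-yl)cyclohexa-2,4-dien-1-one | O=C(c1ccccc1)C1=C(O)C=C(O)C(CC=C(C)C)(CC=C(C)C)C1=O | intermediate
11 | 2-benzoyl-3,5-dihydroxy-6,6-bis(3-methylbut-2-en-1-yl)-4-{[(1R,5S)-2-oxo-5-(prop-1-en-2-yl)cyclopentyl]methyl}cyclohexa-2,4-dien-1-one | C=C(C)[C@H]1CCC(=O)[C@@H]1CC1=C(O)C(CC=C(C)C)(CC=C(C)C)C(=O)C(C(=O)c2ccccc2)=C1O | intermediate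
12 | hypercalin B | C=C(C)[C@H]1CC[C@](C)(O)[C@@H]1CC1=C(O)C(CC=C(C)C)(CC=C(C)C)C(=O)C(C(=O)c2ccccc2)=C1O | target

Total step count: 7. Longest linear sequence: 6 steps (steps 1, 2, 3, 4, 6, 7); step 5 is a one-step side branch.

Steps most likely to fail

Step 3. The ring-closing allylation may discriminate poorly between the two faces of the π-allyl unit, or the enolate may close through oxygen or at the far allyl terminus without funnelling to the cyclopentanone. The fallback sets the stereocentre by conjugate addition and closes the ring at the ketone carbon instead. It uses neither 3 nor 4: it sets out from commercial methyl 4-oxobutanoate and tetramethyl methylenediphosphonate and comes back to the route at 7. A Horner–Wadsworth–Emmons reaction (NaH, THF) should give methyl (E)-5-(dimethoxyphosphoryl)pent-4-enoate F1. Rhodium-catalysed asymmetric conjugate addition of isopropenylboronic acid pinacol ester ([Rh(acac)(C2H4)2], the BINAP enantiomer that delivers the R product, aq. KOH, dioxane, heat; Hayashi–Miyaura reaction on an alkenylphosphonate) should then give methyl (R)-4-[(dimethoxyphosphoryl)methyl]-5-methylhex-5-enoate F2. LiN(iPr)2 (2.2 equiv) in THF at −78 to 0 °C should close the ring by intramolecular acylation of the phosphonate carbanion by the ester (Dieckmann-type) to give 7.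

Step 7. The basic Grignard reagent may enolise the cyclopentanone within the polyanionic substrate instead of adding, or add with too little facial discrimination. The fallback sets out from 11 and comes back at 12, replacing the carbanion by a much less basic ylide and a hydride. After deprotonation of the enols with NaH, dimethylsulfonium methylide (trimethylsulfonium iodide, NaH, DMSO/THF, 0 °C; Corey–Chaykovsky epoxidation) should add from the face anti to the side chain and give 2-benzoyl-3,5-dihydroxy-6,6-bis(3-methylbut-2-en-1-yl)-4-{[(3S,4R,5S)-5-(prop-1-en-2-yl)-1-oxaspiro[2.4]heptan-4-yl]methyl}cyclohexa-2,4-dien-1-one F3. LiEt3BH in THF at 0 °C should open the epoxide at its CH2 terminus and give the methyl carbinol 12.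

Step 5. Alkylation at the free aromatic CH may outrun geminal alkylation, so that the aromatic 3,5-diprenyl isomer dominates. The fallback changes the order of the alkylations; it sets out from 9 and 8 and comes back at 11. Michael addition of 9 (in excess, DBU, THF) to 8 occupies one ring carbon and should give (2R,3S)-2-[(3-benzoyl-2,4,6-trihydroxyphenyl)methyl]-3-(prop-1-en-2-yl)cyclopentan-1-one F4. Prenyl bromide (2.1 equiv) with NaOMe in MeOH should then place both prenyl groups on the one remaining ring carbon, the second with dearomatisation, to give 11.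

Further compounds
F1 | step 3 | methyl (E)-5-(dimethoxyphosphoryl)pent-4-enoate | COC(=O)CC/C=C/P(=O)(OC)OC
F2 | step 3 | methyl (R)-4-[(dimethoxyphosphoryl)methyl]-5-methylhex-5-enoate | C=C(C)[C@@H](CCC(=O)OC)CP(=O)(OC)OC
F3 | step 7 | 2-benzoyl-3,5-dihydroxy-6,6-bis(3-methylbut-2-en-1-yl)-4-{[(3S,4R,5S)-5-(prop-1-en-2-yl)-1-oxaspiro[2.4]heptan-4-yl]methyl}cyclohexa-2,4-dien-1-one | C=C(C)[C@H]1CC[C@]2(OC2)[C@@H]1CC1=C(O)C(CC=C(C)C)(CC=C(C)C)C(=O)C(C(=O)c2ccccc2)=C1O
F4 | step 5 | (2R,3S)-2-[(3-benzoyl-2,4,6-trihydroxyphenyl)methyl]-3-(prop-1-en-2-yl)cyclopentan-1-one | C=C(C)[C@H]1CCC(=O)[C@@H]1Cc1c(O)cc(O)c(C(=O)c2ccccc2)c1O
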